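**Plan**

Ring numbering: C1 = C(CH3)(CH=CHCl), C2 = CH2, C3 = C(CH3)Cl, C4 = CHBr, C5 = CH2, C6 = CHBr; C7=C8 is the chloroalkene.
Enabling feature: the C6 bromide is a neopentyl-type C–Br beside quaternary C1 and cis to the C1 methyl group, which is the pattern an (E)-BrCH=C(CH3)–CHO dienophile already carries; the C4 heteroatom sits 1,4 to C1, where a 2-silyloxy diene places oxygen.
Retrosynthesis: cut C4–Br (from a C4 alcohol, inversion), then C3–Cl and the C4 oxygen back to a C3=C4 silyl enol ether, then C7=C8 back to the C1 aldehyde, then the ring bonds C1–C2 and C5–C6 ([4+2]).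
Forward: bromo enal and silyloxy diene close the only ring; the aldehyde becomes the chloroalkene; C3 is chlorinated, C4 is reduced and then substituted by bromide.
Stereochemistry: C1/C6 relative configuration from the E alkene (suprafacial addition), absolute configuration from a chiral oxazaborolidinium catalyst; C3 by substrate-controlled chlorination; C4 by reagent-controlled reduction, then SN2 inversion; the E chloroalkene from the chromium olefination.

Key step: step 3

Assumption: the β-bromo enal is taken to bind the oxazaborolidinium cation like other 2-substituted acroleins, so that the (R)-diphenylprolinol-derived catalyst gives the (1R,6S) adduct; if the sense of induction were the opposite, the enantiomeric catalyst would be used in the same step.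

**Route**

Step 1
Reactants: 1 methacrolein (2-methylprop-2-enal)
Product: 3 (E)-3-bromo-2-methylprop-2-enal, via 2,3-dibromo-2-methylpropanal 2 (not isolated)
Conditions: Br2 (1.0 equiv), CH2Cl2, 0 °C; then Et3N (1.05 equiv), 0 °C → rt
Reagents that add atoms: bromine, BrBr
Why: Bromine addition to the C=C gives the vicinal dibromide, and because no α-hydrogen is present Et3N can only remove a C3 proton with loss of the tertiary bromide (bromination–dehydrobromination, E2), which should give the conjugated β-bromo enal as the E isomer with bromine trans to formyl.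

Step 2
Reactants: 4 3-methylbut-3-en-2-one; 5 tert-butyldimethylsilyl trifluoromethanesulfonate
Product: 6 2-(tert-butyldimethylsilyloxy)-3-methylbuta-1,3-diene
Conditions: Et3N, CH2Cl2, 0 °C
Reagents that add atoms: tert-butyldimethylsilyl trifluoromethanesulfonate (5), CC(C)(C)[Si](C)(C)OS(=O)(=O)C(F)(F)F
Why: Soft enolisation with silyl triflate and amine (silyl enol ether formation) can only take place at the acetyl methyl group, so the cross-conjugated 2-silyloxy diene should form as a single regioisomer.

Step 3
Reactants: 3 (E)-3-bromo-2-methylprop-2-enal; 6 2-(tert-butyldimethylsilyloxy)-3-methylbuta-1,3-diene (1.5 equiv)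
Product: 7 (1R,6S)-6-bromo-4-(tert-butyldimethylsilyloxy)-1,3-dimethylcyclohex-3-ene-1-carbaldehyde
Conditions: (R)-3,3-diphenyl-1-(2-methylphenyl)tetrahydro-1H,3H-pyrrolo[1,2-c][1,3,2]oxazaborole (20 mol %), Tf2NH (18 mol %), CH2Cl2, −78 → −40 °C; then Et3N
Reagents that add atoms: none
Why: Coordination of the formyl oxygen of 3 to the boron of the chiral oxazaborolidinium cation lowers the enal LUMO, and the diene then adds in a concerted, asynchronous, suprafacial [4+2] cycloaddition (the closest known reaction type is the oxazaborolidinium-catalysed Diels–Alder reaction of 2-substituted acroleins with 2-silyloxy dienes), C5–C6 forming ahead of C1–C2. The six-membered ring closes by this intermolecular [4+2] addition, both new σ bonds being made on one face of the dienophile. The relative configuration at C1 and C6 (bromine cis to the C1 methyl group) is controlled by the E geometry of 3, which a concerted addition carries over unchanged, and the absolute configuration by the catalyst, which holds the s-trans enal through the B–O bond and a formyl C–H···O contact and blocks one of its faces. The step needs regioselectivity, which the silyloxy group secures: it is a far stronger donor than methyl, so its neighbouring CH2 is the nucleophilic terminus and bonds to the β-carbon (C6), leaving oxygen on C4 and methyl on C3. The diene has no terminal substituents, so endo and exo approach lead to the same product, and the adduct, a β-bromo aldehyde with a quaternary α-carbon, has no way to lose HBr.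

Step 4
Reactants: 7 (1R,6S)-6-bromo-4-(tert-butyldimethylsilyloxy)-1,3-dimethylcyclohex-3-ene-1-carbaldehyde
Product: 8 tert-butyl{[(4R,5S)-5-bromo-4-[(E)-2-chloroethenyl]-2,4-dimethylcyclohex-1-en-1-yl]oxy}dimethylsilane
Conditions: CrCl2 (6 equiv), CHCl3 (2 equiv), THF, 65 °C
Reagents that add atoms: chloroform, ClC(Cl)Cl
Why: In the Takai olefination the geminal dichromium species from CHCl3 and CrCl2 adds to the aldehyde and eliminates to the (E)-chloroalkene, while the silyl enol ether and the unactivated secondary bromide should be inert to CrCl2 in THF and no stereocentre is touched.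

Step 5
Reactants: 8 tert-butyl{[(4R,5S)-5-bromo-4-[(E)-2-chloroethenyl]-2,4-dimethylcyclohex-1-en-1-yl]oxy}dimethylsilane
Product: 9 (2R,4R,5S)-5-bromo-2-chloro-4-[(E)-2-chloroethenyl]-2,4-dimethylcyclohexan-1-one
Conditions: NCS (1.05 equiv), CH2Cl2, 0 °C → rt; neutral work-up
Reagents that add atoms: N-chlorosuccinimide, O=C1CCC(=O)N1Cl
Why: Electrophilic α-chlorination of a silyl enol ether can occur only at C3, and the new quaternary centre (Cl cis to the chlorovinyl group, 3R) should be set by substrate control, because in the half-chair with the C1 methyl equatorial and the C6 bromine axial the chair-like axial attack at C3 comes from the face that carries only the flat chlorovinyl group, whereas the other face is screened by the C1 methyl group and the C6 bromine.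

Step 6
Reactants: 9 (2R,4R,5S)-5-bromo-2-chloro-4-[(E)-2-chloroethenyl]-2,4-dimethylcyclohexan-1-one
Product: 10 (1R,2R,4R,5S)-5-bromo-2-chloro-4-[(E)-2-chloroethenyl]-2,4-dimethylcyclohexan-1-ol
Conditions: (S)-1-methyl-3,3-diphenyltetrahydro-1H,3H-pyrrolo[1,2-c][1,3,2]oxazaborole (0.3 equiv), catecholborane (1.5 equiv), toluene, −78 → −40 °C; MeOH, pH 7 buffer
Reagents that add atoms: none
Why: In the Corey–Bakshi–Shibata reduction the (S)-oxazaborolidine should bind the ketone with quaternary C3 as the large and C5 as the small flank and deliver hydride to the face cis to chlorine, setting 4R (OH trans to Cl) under reagent control, while the non-basic borane medium spares the β-bromo ketone from loss of HBr and the chlorohydrin from epoxide closure.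

Step 7
Reactants: 10 (1R,2R,4R,5S)-5-bromo-2-chloro-4-[(E)-2-chloroethenyl]-2,4-dimethylcyclohexan-1-ol
Product: 12 (1R,2S,4S,5R)-2,4-dibromo-1-chloro-5-[(E)-2-chloroethenyl]-1,5-dimethylcyclohexane (target), via C4 triflate 11 (not isolated)
Conditions: Tf2O (1.1 equiv), 2,6-di-tert-butyl-4-methylpyridine, CH2Cl2, −40 °C; then Bu4NBr (4 equiv), −40 °C → rt
Reagents that add atoms: tetrabutylammonium bromide, CCCC[N+](CCCC)(CCCC)CCCC.[Br-]
Why: Sulfonylation is followed by SN2 displacement in which bromide enters C4 opposite the triflate (inversion, giving 4S with Br cis to Cl); C3 has no hydrogen and its chlorine disfavours ionisation, and in the ring conformer with an equatorial triflate neither chlorine nor a hydrogen is antiperiplanar to the leaving group, which should hold back participation and elimination.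

**Compound list**

1 | methacrolein (2-methylprop-2-enal) | CC(=C)C=O | starting material
2 | 2,3-dibromo-2-methylpropanal (racemic) | O=CC(C)(Br)CBr | intermediate
3 | (E)-3-bromo-2-methylprop-2-enal | O=C/C(C)=C/Br | intermediate
4 | 3-methylbut-3-en-2-one | CC(=O)C(C)=C | starting material
5 | tert-butyldimethylsilyl trifluoromethanesulfonate | CC(C)(C)[Si](C)(C)OS(=O)(=O)C(F)(F)F | starting material
6 | 2-(tert-butyldimethylsilyloxy)-3-methylbuta-1,3-diene | C=C(C)C(=C)O[Si](C)(C)C(C)(C)C | intermediate
7 | (1R,6S)-6-bromo-4-(tert-butyldimethylsilyloxy)-1,3-dimethylcyclohex-3-ene-1-carbaldehyde | C[C@]1(C=O)CC(C)=C(O[Si](C)(C)C(C)(C)C)C[C@@H]1Br | intermediate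
8 | tert-butyl{[(4R,5S)-5-bromo-4-[(E)-2-chloroethenyl]-2,4-dimethylcyclohex-1-en-1-yl]oxy}dimethylsilane | C[C@]1(/C=C/Cl)CC(C)=C(O[Si](C)(C)C(C)(C)C)C[C@@H]1Br | intermediate
9 | (2R,4R,5S)-5-bromo-2-chloro-4-[(E)-2-chloroethenyl]-2,4-dimethylcyclohexan-1-one | C[C@]1(/C=C/Cl)C[C@@](C)(Cl)C(=O)C[C@@H]1Br | intermediate
10 | (1R,2R,4R,5S)-5-bromo-2-chloro-4-[(E)-2-chloroethenyl]-2,4-dimethylcyclohexan-1-ol | C[C@]1(/C=C/Cl)C[C@@](C)(Cl)[C@H](O)C[C@@H]1Br | intermediate
11 | (1R,2R,4R,5S)-5-bromo-2-chloro-4-[(E)-2-chloroethenyl]-2,4-dimethylcyclohexyl trifluoromethanesulfonate | C[C@]1(/C=C/Cl)C[C@@](C)(Cl)[C@H](OS(=O)(=O)C(F)(F)F)C[C@@H]1Br | intermediate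
12 | (1R,2S,4S,5R)-2,4-dibromo-1-chloro-5-[(E)-2-chloroethenyl]-1,5-dimethylcyclohexane | C[C@]1(/C=C/Cl)C[C@@](C)(Cl)[C@@H](Br)C[C@@H]1Br | target

**Step count**

Total steps: 7. Longest linear sequence: 6 steps (1 → 3 → 7 → 8 → 9 → 10 → 12; the branch 4 + 5 → 6 is one step and joins at step 3).

**Steps most likely to fail**

Step 7 is the weakest. Backside attack at C4 next to the fully substituted C3 may be slow. Elimination of triflic acid toward C5, or participation of the C3 chlorine (retention at C4 or a 1,2-chlorine shift), could then overtake substitution. The fallback sets out from alcohol 10 and comes back at 12. It drops the sulfonate and activates the alcohol under neutral conditions with Ph3P and CBr4 in toluene (rt → 60 °C, Appel reaction). This would form {(1R,2R,4R,5S)-5-bromo-2-chloro-4-[(E)-2-chloroethenyl]-2,4-dimethylcyclohexyl}oxytriphenylphosphonium bromide F1. In this contact ion pair bromide is held beside C4 and should collapse with inversion to 12 while the oxygen leaves as the phosphine oxide. This is the same reaction class that turns trans-2-chlorocyclohexanols into cis-1,2-dihalides.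

Step 3 comes second. The trisubstituted β-bromo enal may add too slowly. The Lewis acid may divert the silyloxy diene into a stepwise conjugate addition that expels bromide. The catalyst may also discriminate the enal faces incompletely. The fallback sets out from 3 and 6 and comes back at 9. The cycloaddition would be run thermally without any Lewis acid (toluene, 2,6-di-tert-butyl-4-methylphenol, 110 °C, sealed tube), which closes the ionic pathway. It should give 7 as the racemate, that is together with (1S,6R)-6-bromo-4-(tert-butyldimethylsilyloxy)-1,3-dimethylcyclohex-3-ene-1-carbaldehyde F2. Steps 4 and 5 applied to the racemate would also produce tert-butyl{[(4S,5R)-5-bromo-4-[(E)-2-chloroethenyl]-2,4-dimethylcyclohex-1-en-1-yl]oxy}dimethylsilane F3 and (2S,4S,5R)-5-bromo-2-chloro-4-[(E)-2-chloroethenyl]-2,4-dimethylcyclohexan-1-one F4. Preparative chromatography of the racemic ketone on a chiral stationary phase (amylose tris(3,5-dimethylphenylcarbamate), supercritical CO2/isopropanol) would then deliver 9.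

Step 5 comes third. The chlorovinyl group at C1 is not much smaller than methyl, so the two faces of the enol ether may be chlorinated with poor selectivity and the C3 epimer may form. The fallback sets out from 7 and comes back at 10. Chlorination would be done before the olefination, when C1 still carries the much smaller formyl group, which sits axial more readily and hinders the syn-axial electrophile less.

- NCS (CH2Cl2, 0 °C) on 7 should give (1R,2S,5R)-2-bromo-5-chloro-1,5-dimethyl-4-oxocyclohexane-1-carbaldehyde F5.
- (S)-1-methyl-3,3-diphenyltetrahydro-1H,3H-pyrrolo[1,2-c][1,3,2]oxazaborole with BH3·SMe2 (THF, −20 °C) should reduce both carbonyl groups to (1R,2R,4R,5S)-5-bromo-2-chloro-4-(hydroxymethyl)-2,4-dimethylcyclohexan-1-ol F6.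
- TEMPO with PhI(OAc)2 (CH2Cl2, rt) should reoxidise only the primary alcohol to (1R,2S,4R,5R)-2-bromo-5-chloro-4-hydroxy-1,5-dimethylcyclohexane-1-carbaldehyde F7.
- Takai olefination (CrCl2, CHCl3, THF, 65 °C) of this hydroxy aldehyde would give 10.

This order also keeps the silyl enol ether out of the chromium step.

**Further compounds**

F1 | step 7 | {(1R,2R,4R,5S)-5-bromo-2-chloro-4-[(E)-2-chloroethenyl]-2,4-dimethylcyclohexyl}oxytriphenylphosphonium bromide | C[C@]1(/C=C/Cl)C[C@@](C)(Cl)[C@H](O[P+](c2ccccc2)(c2ccccc2)c2ccccc2)C[C@@H]1Br.[Br-]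
F2 | step 3 | (1S,6R)-6-bromo-4-(tert-butyldimethylsilyloxy)-1,3-dimethylcyclohex-3-ene-1-carbaldehyde | C[C@@]1(C=O)CC(C)=C(O[Si](C)(C)C(C)(C)C)C[C@H]1Br
F3 | step 3 | tert-butyl{[(4S,5R)-5-bromo-4-[(E)-2-chloroethenyl]-2,4-dimethylcyclohex-1-en-1-yl]oxy}dimethylsilane | C[C@@]1(/C=C/Cl)CC(C)=C(O[Si](C)(C)C(C)(C)C)C[C@H]1Br
F4 | step 3 | (2S,4S,5R)-5-bromo-2-chloro-4-[(E)-2-chloroethenyl]-2,4-dimethylcyclohexan-1-one | C[C@@]1(/C=C/Cl)C[C@](C)(Cl)C(=O)C[C@H]1Br
F5 | step 5 | (1R,2S,5R)-2-bromo-5-chloro-1,5-dimethyl-4-oxocyclohexane-1-carbaldehyde | C[C@]1(C=O)C[C@@](C)(Cl)C(=O)C[C@@H]1Br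
F6 | step 5 | (1R,2R,4R,5S)-5-bromo-2-chloro-4-(hydroxymethyl)-2,4-dimethylcyclohexan-1-ol | C[C@]1(CO)C[C@@](C)(Cl)[C@H](O)C[C@@H]1Br
F7 | step 5 | (1R,2S,4R,5R)-2-bromo-5-chloro-4-hydroxy-1,5-dimethylcyclohexane-1-carbaldehyde | C[C@]1(C=O)C[C@@](C)(Cl)[C@H](O)C[C@@H]1Br
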